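Amounts first: each target takes one partner, and the partner charge of 0.60 equiv per substrate is smaller than the substrate charge, so I write the balance of the partner, which I treat as the limiting reagent of the target step. At 5.00 d the autumn run reads target 58.2%, which reckons to 3.00% of the partner free. This is my free partner share, one minus the target fraction over the equivalents. Target taken out counts as made, so the balance holds for ash too.

| flask | substrate | partner | temperature | remark | time |
|---|---|---|---|---|---|
| autumn | 0.10 M | 0.60 equiv | 50 °C | the very flask that is asked about, followed so far |  |
| winter | 0.10 M | 0.60 equiv | 35 °C | run made earlier |  |
| flask | 0.10 M | 0.600 equiv | 50 °C |  | 8.0 d |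

- autumn (time / d: target / %, substrate / %): 0.833: 22.3, 22.5; 1.67: 40.4, 5.8; 2.50: 48.1, 1.5; 3.00: 51.7, 0.7; 4.00: 55.4, 1.9; 5.00: 58.2, 0
- winter (time / d: target / %, substrate / %): 1.67: 7.3, 70.3; 4.00: 24.0, 42.1; 5.00: 29.5, 31.8; 6.00: 33.9, 26.4; 8.00: 43.0, 17.1; 10.0: 47.3, 9.9

(readings scatter by 1 percentage point)

- larch: at 8.0 d add partner, 100% of the amount charged, then wait 8.0 d
- cedar: change nothing and wait 8.0 d more
- ash: at 8.0 d take out 90% of the target then present, then wait 8.0 d
- elm: at 8.0 d raise the temperature by 10 K, then wait 8.0 d

- percentages count the substrate that a species holds: one side product counts as two
- target taken out counts as made
- what may be going on: substrate + intermediate -> side product; partner + intermediate -> target; substrate -> intermediate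
- additions bring no volume worth counting

1. target, in percent of the substrate first charged, at 8.0 d
2. the option that brings most further target ("none" if no option brings more than 2 percentage points) (larch / cedar / ash / elm / none)
3. target present, with what was taken out counted in, in percent of the substrate first charged, after larch
4. target present, with what was taken out counted in, in percent of the substrate first charged, after cedar

The first rung in the autumn run is substrate loss: the readings give 1.62 /d between 0.833 d and 1.67 d, a half-life of 0.428 d. So at 2.50 d the substrate reads 1.5% and the target 48.1%, and 50.4% of the charge sits unseen as intermediate and side product, which these readings do not part. The next rung is target growth out of that pool: the target gains 18 percentage points from 0.833 d to 1.67 d, but 2.8 points from 4.00 d to 5.00 d. The last rung is the closing of the free partner share. Multiplied by the equivalents, it gives the room left at 5.00 d for target without new partner: 1.8 points, which is less than the 2 points threshold, though this rests on a reading with a scatter of 1 point. So I put the target at 8.0 d just under 60.0%, and I expect cedar, ash and elm to stay below the threshold. Larch is my choice, because at 5.00 d the readings leave 41.8% of the charge unseen, and new partner may find intermediate there, but these readings do not part that share, so the size of the gain stays open.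

The forecast gives 59.5% now, larch as best, 95% after larch and 60% after cedar, and it says: “The side path looks minor”.

The flask gives 59.2%, and larch is best with 79.8%, against 60.0% after cedar and the forecast's 95%.

substrate + intermediate → side product (k = 0.00454 /M/min, Ea = 86.0 kJ/mol); partner + intermediate → target (k = 0.0144 /M/min, Ea = 58.0 kJ/mol); substrate → intermediate (k = 0.00112 /min, Ea = 116 kJ/mol); (constants at 50 °C) At 8.00 d the side product holds 20.2% and the intermediate 20.6%, so target plus intermediate comes to 79.8%. The free partner share, 3.00% from the reading at 5.00 d, stands at 1.27% in the flask at 8.00 d, a room of 0.76 points, and cedar brings 0.73 points. The neighbour charged with 1.00 equiv of partner reaches target 82.1%, so its share reckons to 17.9%, and that neighbour holds 18% of its partner free.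

All runs come from a simulation on assumed constants.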